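## Retrosynthetic overview

1. The terminal C12'=CH2 is made last by Wittig methylenation of a methyl ketone, which is carried as a dioxolane so that Raney nickel can be used earlier.
2. Key disconnection C1'–C2'–C3': C2' comes from 1,3-dithiane used as a formyl-dianion (acyl-anion) linchpin. In one flask it is alkylated first by a chroman-2-ylmethyl triflate (C1') and then by a C3' iodide; the sulfur is removed afterwards.
3. The chroman ring and the C2 stereocentre are bought intact as (S)-Trolox. No ring of the target is built; a dioxolane (step 4) and a dithiane (step 8) are only temporary rings.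
4. The C3'–C12' piece with both methyl stereocentres comes from (E)-geranylacetone by allylic oxidation of the terminal (E)-methyl and one iridium-catalysed asymmetric hydrogenation of both alkenes.

Assumption: (S)-Trolox and isomerically pure (E)-geranylacetone are bought as such.

Note on descriptors: the target SMILES corresponds to (2R,4'R,8'S). The 8'S label is the natural tocopherol arrangement; only the CIP priority changes because of the terminal alkene. In compounds 12–14 the chroman centre reads S for the same reason (priority of the sulfur-bearing branch), with unchanged geometry.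

## Route

Step 1
Reactants: 1 (S)-Trolox
Product: 2 benzyl (2S)-6-(benzyloxy)-2,5,7,8-tetramethyl-3,4-dihydro-2H-chromene-2-carboxylate
Conditions: BnBr (2.5 equiv), K2CO3 (3 equiv), DMF, 60 °C
Reagents that add atoms: benzyl bromide, BrCc1ccccc1
Why: Williamson-type double O-alkylation of the carboxylate and the hindered phenoxide; the quaternary C2 is untouched.

Step 2
Reactants: 2 benzyl (2S)-6-(benzyloxy)-2,5,7,8-tetramethyl-3,4-dihydro-2H-chromene-2-carboxylate
Product: 3 [(2S)-6-(benzyloxy)-2,5,7,8-tetramethyl-3,4-dihydro-2H-chromen-2-yl]methanol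
Conditions: LiAlH4, THF, 0 °C to rt
Reagents that add atoms: none
Why: Hydride reduction of the ester to the primary alcohol; the aryl benzyl ether and the stereocentre are inert.

Step 3
Reactants: 3 [(2S)-6-(benzyloxy)-2,5,7,8-tetramethyl-3,4-dihydro-2H-chromen-2-yl]methanol
Product: 4 [(2S)-6-(benzyloxy)-2,5,7,8-tetramethyl-3,4-dihydro-2H-chromen-2-yl]methyl trifluoromethanesulfonate
Conditions: Tf2O, pyridine, CH2Cl2, −78 to −30 °C; cold work-up, used at once
Reagents that add atoms: trifluoromethanesulfonic anhydride, O=S(=O)(OS(=O)(=O)C(F)(F)F)C(F)(F)F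
Why: O-sulfonylation gives the only leaving group reactive enough for SN2 at this neopentyl-type carbon, which has no β-hydrogen and so cannot eliminate.

Step 4
Reactants: 5 (5E)-6,10-dimethylundeca-5,9-dien-2-one ((E)-geranylacetone)
Product: 6 2-[(3E)-4,8-dimethylnona-3,7-dien-1-yl]-2-methyl-1,3-dioxolane
Conditions: HOCH2CH2OH, pyridinium p-toluenesulfonate (cat.), benzene, reflux, Dean–Stark
Reagents that add atoms: ethylene glycol, OCCO
Why: Ketalisation with azeotropic water removal masks the ketone against the organolithium chemistry of step 8; the mild acid leaves the trisubstituted alkenes alone.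

Step 5
Reactants: 6 2-[(3E)-4,8-dimethylnona-3,7-dien-1-yl]-2-methyl-1,3-dioxolane
Product: 7 (2E,6E)-2,6-dimethyl-9-(2-methyl-1,3-dioxolan-2-yl)nona-2,6-dien-1-ol
Conditions: SeO2 (0.1 equiv), t-BuOOH (2 equiv), salicylic acid (0.1 equiv), CH2Cl2, 0 °C to rt
Reagents that add atoms: tert-butyl hydroperoxide, CC(C)(C)OO; selenium dioxide (oxygen relay), O=[Se]=O
Why: Allylic oxidation by ene reaction and [2,3]-shift attacks the (E)-methyl of the terminal, most electron-rich alkene and gives the (E)-allylic alcohol (expect about 50 %).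

Step 6
Reactants: 7 (2E,6E)-2,6-dimethyl-9-(2-methyl-1,3-dioxolan-2-yl)nona-2,6-dien-1-ol
Product: 8 (2R,6S)-2,6-dimethyl-9-(2-methyl-1,3-dioxolan-2-yl)nonan-1-ol
Conditions: H2 (50 bar), [Ir(cod)(L*)][B(C6H3(CF3)2)4] (1 mol %), CH2Cl2, rt; L* = the enantiomer of 2-phenyl-8-(di-tert-butylphosphinooxy)-5,6,7,8-tetrahydroquinoline that reduces 6 itself to the (4S)-ketal (unnatural series)
Reagents that add atoms: none
Why: Iridium N,P-catalysed asymmetric hydrogenation of unfunctionalised trisubstituted alkenes; both (E)-alkenes have the same local pattern (CH3 and CH2X on one carbon, H on the other), so one catalyst enantiomer adds H2 to the same face at both and sets C2 (R) and C6 (S) together.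

Step 7
Reactants: 8 (2R,6S)-2,6-dimethyl-9-(2-methyl-1,3-dioxolan-2-yl)nonan-1-ol
Product: 9 2-[(4S,8R)-9-iodo-4,8-dimethylnonyl]-2-methyl-1,3-dioxolane
Conditions: I2, PPh3, imidazole, CH2Cl2, 0 °C to rt
Reagents that add atoms: iodine, [I][I]
Why: Appel iodination at the primary carbon; the adjacent stereocentre is not involved and imidazole buffers the acid so the ketal survives.

Step 8
Reactants: 10 1,3-dithiane; 4 [(2S)-6-(benzyloxy)-2,5,7,8-tetramethyl-3,4-dihydro-2H-chromen-2-yl]methyl trifluoromethanesulfonate; 9 2-[(4S,8R)-9-iodo-4,8-dimethylnonyl]-2-methyl-1,3-dioxolane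
Product: 14 2-[(4S,8R)-9-(2-{[(2S)-6-(benzyloxy)-2,5,7,8-tetramethyl-3,4-dihydro-2H-chromen-2-yl]methyl}-1,3-dithian-2-yl)-4,8-dimethylnonyl]-2-methyl-1,3-dioxolane, via 2-lithio-1,3-dithiane 11 (not isolated), via chromanylmethyl dithiane 12 (not isolated), via lithiated chromanylmethyl dithiane 13 (not isolated)
Conditions: 10 (1.0 equiv), n-BuLi (1.0 equiv), THF, −30 °C; HMPA, then 4 (1.0 equiv), −78 to −20 °C; t-BuLi (1.1 equiv), −78 °C, 10 min; then 9 (1.0 equiv), −78 to 0 °C
Reagents that add atoms: none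
Why: One-flask Corey–Seebach double alkylation in which the dithiane carbon (masked carbonyl, C2') acts as an acyl anion toward two electrophilic carbons: the small 2-lithio-1,3-dithiane displaces the triflate (no elimination possible), and the second anion, whose aryloxy group is γ and so cannot be expelled, is alkylated by the β-branched primary iodide; no stereocentre is touched.

Step 9
Reactants: 14 2-[(4S,8R)-9-(2-{[(2S)-6-(benzyloxy)-2,5,7,8-tetramethyl-3,4-dihydro-2H-chromen-2-yl]methyl}-1,3-dithian-2-yl)-4,8-dimethylnonyl]-2-methyl-1,3-dioxolane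
Product: 16 (6S,10R)-13-[(2R)-6-hydroxy-2,5,7,8-tetramethyl-3,4-dihydro-2H-chromen-2-yl]-6,10-dimethyltridecan-2-one, via chromanol dioxolane 15 (not isolated)
Conditions: Raney Ni (W-2, excess), H2 (1 atm), EtOH, reflux; filter; then 1 M HCl, THF–H2O, rt
Reagents that add atoms: water, O
Why: Raney nickel hydrogenolysis removes both C–S bonds (C2' becomes CH2) and the aryl benzyl ether in one operation, which is possible because no alkene is present yet; dilute acid then hydrolyses the dioxolane to the methyl ketone.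

Step 10
Reactants: 16 (6S,10R)-13-[(2R)-6-hydroxy-2,5,7,8-tetramethyl-3,4-dihydro-2H-chromen-2-yl]-6,10-dimethyltridecan-2-one
Product: 17 (2R)-2,5,7,8-tetramethyl-2-[(4R,8S)-4,8,12-trimethyltridec-12-en-1-yl]-3,4-dihydro-2H-chromen-6-ol (CNP0115007.1)
Conditions: Ph3PCH3Br (4 equiv), KOt-Bu (4 equiv), THF, 0 °C to rt, under argon; aqueous NH4Cl work-up
Reagents that add atoms: methyltriphenylphosphonium bromide, C[P+](c1ccccc1)(c1ccccc1)c1ccccc1.[Br-]
Why: Wittig methylenation of the unhindered methyl ketone gives only the 1,1-disubstituted alkene; one equivalent of ylide is spent on the phenol, which is recovered on work-up.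

## Compound list

1 | (2S)-6-hydroxy-2,5,7,8-tetramethyl-3,4-dihydro-2H-chromene-2-carboxylic acid ((S)-Trolox) | OC(=O)[C@]1(C)CCc2c(C)c(O)c(C)c(C)c2O1 | starting material
2 | benzyl (2S)-6-(benzyloxy)-2,5,7,8-tetramethyl-3,4-dihydro-2H-chromene-2-carboxylate | O=C(OCc1ccccc1)[C@]1(C)CCc2c(C)c(OCc3ccccc3)c(C)c(C)c2O1 | intermediate
3 | [(2S)-6-(benzyloxy)-2,5,7,8-tetramethyl-3,4-dihydro-2H-chromen-2-yl]methanol | OC[C@]1(C)CCc2c(C)c(OCc3ccccc3)c(C)c(C)c2O1 | intermediate
4 | [(2S)-6-(benzyloxy)-2,5,7,8-tetramethyl-3,4-dihydro-2H-chromen-2-yl]methyl trifluoromethanesulfonate | O=S(=O)(OC[C@]1(C)CCc2c(C)c(OCc3ccccc3)c(C)c(C)c2O1)C(F)(F)F | intermediate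
5 | (5E)-6,10-dimethylundeca-5,9-dien-2-one ((E)-geranylacetone) | CC(=O)CC/C=C(\C)CCC=C(C)C | starting material
6 | 2-[(3E)-4,8-dimethylnona-3,7-dien-1-yl]-2-methyl-1,3-dioxolane | CC1(CC/C=C(\C)CCC=C(C)C)OCCO1 | intermediate
7 | (2E,6E)-2,6-dimethyl-9-(2-methyl-1,3-dioxolan-2-yl)nona-2,6-dien-1-ol | CC1(CC/C=C(\C)CC/C=C(\C)CO)OCCO1 | intermediate
8 | (2R,6S)-2,6-dimethyl-9-(2-methyl-1,3-dioxolan-2-yl)nonan-1-ol | CC1(CCC[C@@H](C)CCC[C@@H](C)CO)OCCO1 | intermediate
9 | 2-[(4S,8R)-9-iodo-4,8-dimethylnonyl]-2-methyl-1,3-dioxolane | CC1(CCC[C@@H](C)CCC[C@@H](C)CI)OCCO1 | intermediate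
10 | 1,3-dithiane | C1CSCSC1 | starting material
11 | 2-lithio-1,3-dithiane | [Li]C1SCCCS1 | intermediate
12 | 2-{[(2S)-6-(benzyloxy)-2,5,7,8-tetramethyl-3,4-dihydro-2H-chromen-2-yl]methyl}-1,3-dithiane | C1CSC(C[C@]2(C)CCc3c(C)c(OCc4ccccc4)c(C)c(C)c3O2)SC1 | intermediate
13 | 2-{[(2S)-6-(benzyloxy)-2,5,7,8-tetramethyl-3,4-dihydro-2H-chromen-2-yl]methyl}-2-lithio-1,3-dithiane | [Li]C1(C[C@]2(C)CCc3c(C)c(OCc4ccccc4)c(C)c(C)c3O2)SCCCS1 | intermediate
14 | 2-[(4S,8R)-9-(2-{[(2S)-6-(benzyloxy)-2,5,7,8-tetramethyl-3,4-dihydro-2H-chromen-2-yl]methyl}-1,3-dithian-2-yl)-4,8-dimethylnonyl]-2-methyl-1,3-dioxolane | CC1(CCC[C@@H](C)CCC[C@@H](C)CC2(C[C@]3(C)CCc4c(C)c(OCc5ccccc5)c(C)c(C)c4O3)SCCCS2)OCCO1 | intermediate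
15 | (2R)-2-[(4R,8S)-4,8-dimethyl-11-(2-methyl-1,3-dioxolan-2-yl)undecyl]-2,5,7,8-tetramethyl-3,4-dihydro-2H-chromen-6-ol | CC1(CCC[C@@H](C)CCC[C@@H](C)CCC[C@]2(C)CCc3c(C)c(O)c(C)c(C)c3O2)OCCO1 | intermediate
16 | (6S,10R)-13-[(2R)-6-hydroxy-2,5,7,8-tetramethyl-3,4-dihydro-2H-chromen-2-yl]-6,10-dimethyltridecan-2-one | CC(=O)CCC[C@@H](C)CCC[C@@H](C)CCC[C@]1(C)CCc2c(C)c(O)c(C)c(C)c2O1 | intermediate
17 | (2R)-2,5,7,8-tetramethyl-2-[(4R,8S)-4,8,12-trimethyltridec-12-en-1-yl]-3,4-dihydro-2H-chromen-6-ol | C=C(C)CCC[C@@H](C)CCC[C@@H](C)CCC[C@]1(C)CCc2c(C)c(O)c(C)c(C)c2O1 | target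

## Step count and risks

Total steps: 10. Longest linear sequence: 7 (steps 4, 5, 6, 7, 8, 9, 10).

Most likely to fail, with fallbacks:

Step 8 (SN2 at the neopentyl-type triflate, then alkylation of a hindered dithiane anion). The fallback sets out from 3 and comes back at 12. Oxidise 3 (SO3·pyridine, DMSO, Et3N) to (2S)-6-(benzyloxy)-2,5,7,8-tetramethyl-3,4-dihydro-2H-chromene-2-carbaldehyde F1. Peterson olefination with 2-lithio-2-(trimethylsilyl)-1,3-dithiane passes through the silyl carbinol 1-[(2S)-6-(benzyloxy)-2,5,7,8-tetramethyl-3,4-dihydro-2H-chromen-2-yl]-1-[2-(trimethylsilyl)-1,3-dithian-2-yl]methanol F2 (lithium alkoxide, not isolated) and gives the ketene dithioacetal 2-{[(2S)-6-(benzyloxy)-2,5,7,8-tetramethyl-3,4-dihydro-2H-chromen-2-yl]methylidene}-1,3-dithiane F3. Ionic hydrogenation (Et3SiH, CF3CO2H, CH2Cl2) gives 12, now isolated, which is lithiated with t-BuLi to 13 and alkylated with 9 to 14 as in step 8. The substitution at the hindered carbon is replaced by a carbonyl addition, and the dithiane still acts as the acyl anion for the bond to C3'.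

Step 6 (one catalyst must control two different alkenes; the hydroxyl group may disturb face selection or cause isomerisation at the allylic alcohol). The fallback sets out from 7 and comes back at 8. First reduce only the allylic-alcohol alkene by hydroxyl-directed hydrogenation with Ru(OAc)2(BINAP) (the BINAP enantiomer that gives the 2R alcohol; H2 30 bar, MeOH), which leaves the isolated alkene untouched and gives (2R,6E)-2,6-dimethyl-9-(2-methyl-1,3-dioxolan-2-yl)non-6-en-1-ol F4. The remaining purely alkyl-substituted alkene of F4 is then reduced with the iridium catalyst of step 6 to 8. Each centre is thus set by the control element best suited to it, instead of both at once.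

Step 5 (modest yield, over-oxidation, some attack at the inner alkene). The fallback sets out from 6 and comes back at 7. Terminal-selective bromohydrin formation (NBS, aqueous THF, 0 °C) gives (6E)-3-bromo-2,6-dimethyl-9-(2-methyl-1,3-dioxolan-2-yl)non-6-en-2-ol F5. K2CO3 in MeOH closes it to the epoxide 2-[(3E)-6-(3,3-dimethyloxiran-2-yl)-4-methylhex-3-en-1-yl]-2-methyl-1,3-dioxolane F6. LiNEt2 in ether opens the epoxide to the secondary allylic alcohol (6E)-2,6-dimethyl-9-(2-methyl-1,3-dioxolan-2-yl)nona-1,6-dien-3-ol F7. A 1,3-transposition with Ph3SiOReO3 (cat., ether, −50 to 0 °C) then moves the hydroxyl group to the primary position with the more substituted (E)-alkene, giving 7.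

Further compounds

F1 | step 8 | (2S)-6-(benzyloxy)-2,5,7,8-tetramethyl-3,4-dihydro-2H-chromene-2-carbaldehyde | O=C[C@]1(C)CCc2c(C)c(OCc3ccccc3)c(C)c(C)c2O1
F2 | step 8 | 1-[(2S)-6-(benzyloxy)-2,5,7,8-tetramethyl-3,4-dihydro-2H-chromen-2-yl]-1-[2-(trimethylsilyl)-1,3-dithian-2-yl]methanol (carbinol centre unassigned) | OC([C@]1(C)CCc2c(C)c(OCc3ccccc3)c(C)c(C)c2O1)C1([Si](C)(C)C)SCCCS1
F3 | step 8 | 2-{[(2S)-6-(benzyloxy)-2,5,7,8-tetramethyl-3,4-dihydro-2H-chromen-2-yl]methylidene}-1,3-dithiane | S1CCCSC1=C[C@]1(C)CCc2c(C)c(OCc3ccccc3)c(C)c(C)c2O1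
F4 | step 6 | (2R,6E)-2,6-dimethyl-9-(2-methyl-1,3-dioxolan-2-yl)non-6-en-1-ol | CC1(CC/C=C(\C)CCC[C@@H](C)CO)OCCO1
F5 | step 5 | (6E)-3-bromo-2,6-dimethyl-9-(2-methyl-1,3-dioxolan-2-yl)non-6-en-2-ol (racemic at C3) | CC1(CC/C=C(\C)CCC(Br)C(C)(C)O)OCCO1
F6 | step 5 | 2-[(3E)-6-(3,3-dimethyloxiran-2-yl)-4-methylhex-3-en-1-yl]-2-methyl-1,3-dioxolane (racemic) | CC1(CC/C=C(\C)CCC2OC2(C)C)OCCO1
F7 | step 5 | (6E)-2,6-dimethyl-9-(2-methyl-1,3-dioxolan-2-yl)nona-1,6-dien-3-ol (racemic) | CC1(CC/C=C(\C)CCC(O)C(C)=C)OCCO1
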